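**Assumption:** the SMILES is read literally, i.e. (2R) at the chromene carbon and a trans-fused (3aS,7aR) ring junction; [(1S)-endo]-(−)-3-bromocamphor is taken as a catalogue compound (otherwise one step from (1S)-(−)-camphor with Br2 in AcOH).

## Retrosynthetic overview

1. The pyran ring of the chromene is closed last: aryl C8a–O bond from the tertiary carbinol oxygen onto an arene C–H (photocatalytic dehydrogenative cyclisation) after Heck arylation of a vinyl group. The C2 stereocentre is the untouched carbinol carbon of (R)-linalool.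
2. The cyclohexenone ring comes from an intramolecular aldol condensation (C5=C6) of a 1,5-diketone.
3. The 1,5-diketone comes from the C6–C7 bond, made by nickel/photoredox coupling of a neopentyl bromide with a linalool-derived C5 aldehyde (light-driven fragment union).
4. The trans-1,2-dimethylcyclopentane with both quaternary centres comes from (1S)-3-bromocamphor: C9 bromination, C2–C3 cleavage, excision of C3. Camphor C1/C7/C9/C2 become C3a/C7a/C7/C4.
5. Ring order: cyclopentane (bought in camphor), then cyclohexenone (aldol), then pyran ring (last).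

## Route

Step 1
Reactants: 1 (R)-(−)-linalool, (3R)-3,7-dimethylocta-1,6-dien-3-ol
Product: 2 triethyl{[(3R)-3,7-dimethylocta-1,6-dien-3-yl]oxy}silane
Conditions: TESOTf, 2,6-lutidine, CH2Cl2, −78 → 0 °C
Reagents that add atoms: triethylsilyl triflate, CC[Si](CC)(CC)OS(=O)(=O)C(F)(F)F
Why: Silyl triflate silylation of a hindered tertiary alcohol breaks no bond to the bought stereocentre, and the silyl ether later blocks retro-aldol cleavage and elimination at this carbon.

Step 2
Reactants: 2 triethyl{[(3R)-3,7-dimethylocta-1,6-dien-3-yl]oxy}silane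
Product: 3 (4R)-4-methyl-4-[(triethylsilyl)oxy]hex-5-enal
Conditions: O3, CH2Cl2, −78 °C (Sudan Red 7B end point); then Me2S, −78 → 20 °C
Reagents that add atoms: ozone, O=[O+][O-]
Why: Chemoselective ozonolysis, because electrophilic ozone cleaves the electron-rich trisubstituted alkene far faster than the monosubstituted vinyl group beside the quaternary silyloxy carbon, and the dye marks the end point.

Step 3
Reactants: 3 (4R)-4-methyl-4-[(triethylsilyl)oxy]hex-5-enal
Product: 5 (3R)-3-methyl-3-[(triethylsilyl)oxy]pent-4-enal, via enamine 4 (not isolated)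
Conditions: morpholine (1.0 equiv), 4 Å MS, CH2Cl2, 0 → 20 °C; then O2, tetraphenylporphyrin (cat.), white LEDs, −40 → 20 °C
Reagents that add atoms: dioxygen, O=O
Why: One-carbon degradation by enamine formation and singlet-oxygen cleavage of the enamine C=C bond (enamine photooxygenation); the vinyl group has no allylic hydrogen for an ene reaction and the stereocentre is not involved.

Step 4
Reactants: 6 [(1S)-endo]-(−)-3-bromocamphor, (1S,3R,4R)-3-bromo-1,7,7-trimethylbicyclo[2.2.1]heptan-2-one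
Product: 7 (1S,3R,4R,7S)-3-bromo-7-(bromomethyl)-1,7-dimethylbicyclo[2.2.1]heptan-2-one (3,9-dibromocamphor, CH2Br anti to the carbonyl)
Conditions: Br2, ClSO3H, 20 °C
Reagents that add atoms: bromine, BrBr
Why: Known C9 bromination of 3-bromocamphor in strong acid through a Wagner–Meerwein/Nametkin shift sequence, which brominates only the bridge methyl anti to the carbonyl, so C7 becomes a stereocentre under control of the bought skeleton.

Step 5
Reactants: 7 (1S,3R,4R,7S)-3-bromo-7-(bromomethyl)-1,7-dimethylbicyclo[2.2.1]heptan-2-one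
Product: 8 (1S,2S,3R)-2-(bromomethyl)-1,2-dimethylcyclopentane-1,3-dicarboxylic acid
Conditions: HNO3 (65%), NH4VO3 (cat.), 85 °C
Reagents that add atoms: nitric acid, O[N+](=O)[O-]; water, O
Why: Nitric acid oxidative cleavage of the α-bromo ketone between C2 and C3 (the classical camphor to camphoric acid oxidation) gives the cis-1,3-diacid; the two quaternary centres have no enolisable hydrogen, and the CO2H on C1 is trans to CH2Br.

Step 6
Reactants: 8 (1S,2S,3R)-2-(bromomethyl)-1,2-dimethylcyclopentane-1,3-dicarboxylic acid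
Product: 11 (1S,2S)-2-(bromomethyl)-1,2-dimethylcyclopentane-1-carboxylic acid, via cyclic anhydride 9 (not isolated), via Barton ester 10 (not isolated)
Conditions: DCC, CH2Cl2, 20 °C; then 1-hydroxypyridine-2(1H)-thione, DMAP (cat.), 0 °C, dark; then t-BuSH, 250 W tungsten lamp, 20 °C
Reagents that add atoms: none
Why: Barton reductive decarboxylation: the anhydride is opened at the less hindered secondary carbonyl and light plus thiol replace that carboxyl by hydrogen (photolysis drains the ester as it forms), which erases the C3 stereocentre and leaves the trans-1,2-dimethyl pair from camphor.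

Step 7
Reactants: 11 (1S,2S)-2-(bromomethyl)-1,2-dimethylcyclopentane-1-carboxylic acid; 12 4-chloro-2-methylbutan-2-ol
Product: 14 1-[(1S,2S)-2-(bromomethyl)-1,2-dimethylcyclopentyl]-4-hydroxy-4-methylpentan-1-one, via acid chloride 13 (not isolated)
Conditions: (COCl)2, DMF (cat.), CH2Cl2, 0 → 20 °C; then ClMgOC(Me)2CH2CH2MgCl (from 12, i-PrMgCl, then Mg, THF, 65 °C), Fe(acac)3 (5 mol%), THF, −78 °C
Reagents that add atoms: none
Why: Iron-catalysed acylation of a Grignard reagent by an acid chloride stops at the ketone (the carbonyl sits on a quaternary carbon) and is much faster than any reaction at the neopentyl bromide; no stereocentre is touched.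

Step 8
Reactants: 14 1-[(1S,2S)-2-(bromomethyl)-1,2-dimethylcyclopentyl]-4-hydroxy-4-methylpentan-1-one; 5 (3R)-3-methyl-3-[(triethylsilyl)oxy]pent-4-enal
Product: 16 (3aS,7aR)-5-(2-hydroxy-2-methylpropyl)-3a,7a-dimethyl-6-{(2R)-2-methyl-2-[(triethylsilyl)oxy]but-3-en-1-yl}-1,2,3,3a,7,7a-hexahydro-4H-inden-4-one, via 1,5-diketone 15 (not isolated)
Conditions: Ir[dF(CF3)ppy]2(dtbbpy)PF6 (1 mol%), NiBr2(dme) (10 mol%), dtbbpy, quinuclidine (10 mol%), K2CO3, 1,4-dioxane, 450 nm LEDs, 25 °C; then KOt-Bu (cat.), t-BuOH, 0 → 40 °C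
Reagents that add atoms: none
Why: The photogenerated quinuclidinium radical cation abstracts the aldehyde hydrogen of 5, nickel captures the acyl radical and activates the neopentyl C–Br bond of 14 by a radical oxidative addition that is little affected by the β-quaternary centre, and reductive elimination forms the C6–C7 bond (nickel/hydrogen-atom-transfer/photoredox aldehyde C–H alkylation); base then closes the only unstrained aldol (C5 enolate onto the C6 ketone) and dehydrates it to the tetrasubstituted enone (intramolecular aldol condensation) without forming or touching a stereocentre.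

Step 9
Reactants: 16 (3aS,7aR)-5-(2-hydroxy-2-methylpropyl)-3a,7a-dimethyl-6-{(2R)-2-methyl-2-[(triethylsilyl)oxy]but-3-en-1-yl}-1,2,3,3a,7,7a-hexahydro-4H-inden-4-one; 17 1-bromo-3-methoxy-5-methylbenzene
Product: 19 (3aS,7aR)-6-[(2R,3E)-2-hydroxy-4-(3-methoxy-5-methylphenyl)-2-methylbut-3-en-1-yl]-5-(2-hydroxy-2-methylpropyl)-3a,7a-dimethyl-1,2,3,3a,7,7a-hexahydro-4H-inden-4-one, via silyl ether 18 (not isolated)
Conditions: Pd(OAc)2 (5 mol%), P(o-tol)3, Et3N, DMF, 100 °C; then TBAF, AcOH, THF, 20 °C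
Reagents that add atoms: none
Why: Mizoroki–Heck arylation at the terminal vinyl carbon (the quaternary neighbour leaves only the benzylic β-hydrogen, so a single E-styrene forms and the tetrasubstituted enone does not insert), followed by buffered fluoride cleavage of the silyl ether.

Step 10
Reactants: 19 (3aS,7aR)-6-[(2R,3E)-2-hydroxy-4-(3-methoxy-5-methylphenyl)-2-methylbut-3-en-1-yl]-5-(2-hydroxy-2-methylpropyl)-3a,7a-dimethyl-1,2,3,3a,7,7a-hexahydro-4H-inden-4-one
Product: 21 (3aS,7aR)-5-(2-hydroxy-2-methylpropyl)-6-{[(2R)-6-methoxy-2,8-dimethyl-2H-chromen-2-yl]methyl}-3a,7a-dimethyl-1,2,3,3a,7,7a-hexahydro-4H-inden-4-one, via Z-styrene 20 (not isolated)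
Conditions: fac-Ir(ppy)3 (1 mol%), MeCN, 450 nm LEDs, N2, 25 °C; then 9-mesityl-10-methylacridinium tetrafluoroborate (5 mol%), Co(dmgH)2(py)Cl (5 mol%), 450 nm LEDs, N2, 25 °C
Reagents that add atoms: none
Why: Proposed new method: after a known triplet-sensitised E→Z isomerisation (the Z-styrene is twisted out of conjugation by the quaternary carbinol and accumulates), the excited acridinium oxidises the electron-rich styrene to its radical cation, the tertiary hydroxyl now held beside the ring attacks the ring carbon ortho to the alkene and para to the methoxy group (highest positive charge, six-membered transition state), and the cobaloxime takes electron and proton from the cyclohexadienyl radical and releases H2, so the aryl C–O bond of the chromene forms with no bond to the linalool-derived C2 broken (retention); oxygen is excluded because the chromene is easier to oxidise than its precursor; the closest known reaction types are the photocatalytic E→Z isomerisation/oxidative lactonisation of cinnamic acids to coumarins and acridinium/cobaloxime arene C–H amination or etherification with hydrogen evolution, neither shown for a tertiary allylic alcohol closing a 2H-chromene.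

## Compound list

1 | (R)-(−)-linalool, (3R)-3,7-dimethylocta-1,6-dien-3-ol | CC(C)=CCC[C@](C)(C=C)O | starting material
2 | triethyl{[(3R)-3,7-dimethylocta-1,6-dien-3-yl]oxy}silane | CC(C)=CCC[C@](C)(C=C)O[Si](CC)(CC)CC | intermediate
3 | (4R)-4-methyl-4-[(triethylsilyl)oxy]hex-5-enal | O=CCC[C@](C)(C=C)O[Si](CC)(CC)CC | intermediate
4 | 4-{(1E,4R)-4-methyl-4-[(triethylsilyl)oxy]hexa-1,5-dien-1-yl}morpholine | O1CCN(CC1)/C=C/C[C@](C)(C=C)O[Si](CC)(CC)CC | intermediate
5 | (3R)-3-methyl-3-[(triethylsilyl)oxy]pent-4-enal | O=CC[C@](C)(C=C)O[Si](CC)(CC)CC | intermediate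
6 | [(1S)-endo]-(−)-3-bromocamphor, (1S,3R,4R)-3-bromo-1,7,7-trimethylbicyclo[2.2.1]heptan-2-one | C[C@]12CC[C@H](C1(C)C)[C@@H](Br)C2=O | starting material
7 | (1S,3R,4R,7S)-3-bromo-7-(bromomethyl)-1,7-dimethylbicyclo[2.2.1]heptan-2-one | C[C@]12CC[C@H]([C@]1(C)CBr)[C@@H](Br)C2=O | intermediate
8 | (1S,2S,3R)-2-(bromomethyl)-1,2-dimethylcyclopentane-1,3-dicarboxylic acid | C[C@]1(C(=O)O)CC[C@@H](C(=O)O)[C@]1(C)CBr | intermediate
9 | (1S,5R,8S)-8-(bromomethyl)-1,8-dimethyl-3-oxabicyclo[3.2.1]octane-2,4-dione | C[C@]12CC[C@H]([C@]1(C)CBr)C(=O)OC2=O | intermediate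
10 | (1S,2S,3R)-2-(bromomethyl)-1,2-dimethyl-3-{[(2-thioxopyridin-1(2H)-yl)oxy]carbonyl}cyclopentane-1-carboxylic acid | C[C@]1(C(=O)O)CC[C@@H](C(=O)On2ccccc2=S)[C@]1(C)CBr | intermediate
11 | (1S,2S)-2-(bromomethyl)-1,2-dimethylcyclopentane-1-carboxylic acid | C[C@]1(C(=O)O)CCC[C@]1(C)CBr | intermediate
12 | 4-chloro-2-methylbutan-2-ol | CC(C)(O)CCCl | starting material
13 | (1S,2S)-2-(bromomethyl)-1,2-dimethylcyclopentane-1-carbonyl chloride | C[C@]1(C(=O)Cl)CCC[C@]1(C)CBr | intermediate
14 | 1-[(1S,2S)-2-(bromomethyl)-1,2-dimethylcyclopentyl]-4-hydroxy-4-methylpentan-1-one | C[C@]1(C(=O)CCC(C)(C)O)CCC[C@]1(C)CBr | intermediate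
15 | 1-[(1S,2R)-1,2-dimethyl-2-{(4R)-4-methyl-2-oxo-4-[(triethylsilyl)oxy]hex-5-en-1-yl}cyclopentyl]-4-hydroxy-4-methylpentan-1-one | C[C@]1(C(=O)CCC(C)(C)O)CCC[C@]1(C)CC(=O)C[C@](C)(C=C)O[Si](CC)(CC)CC | intermediate
16 | (3aS,7aR)-5-(2-hydroxy-2-methylpropyl)-3a,7a-dimethyl-6-{(2R)-2-methyl-2-[(triethylsilyl)oxy]but-3-en-1-yl}-1,2,3,3a,7,7a-hexahydro-4H-inden-4-one | C=C[C@@](C)(CC1=C(CC(C)(C)O)C(=O)[C@@]2(C)CCC[C@]2(C)C1)O[Si](CC)(CC)CC | intermediate
17 | 1-bromo-3-methoxy-5-methylbenzene | COc1cc(C)cc(Br)c1 | starting material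
18 | (3aS,7aR)-5-(2-hydroxy-2-methylpropyl)-6-{(2R,3E)-4-(3-methoxy-5-methylphenyl)-2-methyl-2-[(triethylsilyl)oxy]but-3-en-1-yl}-3a,7a-dimethyl-1,2,3,3a,7,7a-hexahydro-4H-inden-4-one | COc1cc(C)cc(/C=C/[C@@](C)(CC2=C(CC(C)(C)O)C(=O)[C@@]3(C)CCC[C@]3(C)C2)O[Si](CC)(CC)CC)c1 | intermediate
19 | (3aS,7aR)-6-[(2R,3E)-2-hydroxy-4-(3-methoxy-5-methylphenyl)-2-methylbut-3-en-1-yl]-5-(2-hydroxy-2-methylpropyl)-3a,7a-dimethyl-1,2,3,3a,7,7a-hexahydro-4H-inden-4-one | COc1cc(C)cc(/C=C/[C@@](C)(CC2=C(CC(C)(C)O)C(=O)[C@@]3(C)CCC[C@]3(C)C2)O)c1 | intermediate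
20 | (3aS,7aR)-6-[(2R,3Z)-2-hydroxy-4-(3-methoxy-5-methylphenyl)-2-methylbut-3-en-1-yl]-5-(2-hydroxy-2-methylpropyl)-3a,7a-dimethyl-1,2,3,3a,7,7a-hexahydro-4H-inden-4-one | COc1cc(C)cc(/C=C\[C@@](C)(CC2=C(CC(C)(C)O)C(=O)[C@@]3(C)CCC[C@]3(C)C2)O)c1 | intermediate
21 | (3aS,7aR)-5-(2-hydroxy-2-methylpropyl)-6-{[(2R)-6-methoxy-2,8-dimethyl-2H-chromen-2-yl]methyl}-3a,7a-dimethyl-1,2,3,3a,7,7a-hexahydro-4H-inden-4-one | COc1cc(C)c2c(c1)C=C[C@@](C)(CC1=C(CC(C)(C)O)C(=O)[C@@]3(C)CCC[C@]3(C)C1)O2 | target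

## Step count and weak points

Total step count: 10. Longest linear sequence: 7 steps (6 to 21, steps 4 to 10); the linalool branch is 6 steps (1 to 21).

**Step 5 (hot nitric acid on a dibromide).** Over-oxidation or loss of the neopentyl bromide could lower the yield. The fallback sets out from 7 and comes back at 8. Zn dust in AcOH at 20 °C removes only the α-bromine and gives (1S,4S,7S)-7-(bromomethyl)-1,7-dimethylbicyclo[2.2.1]heptan-2-one F1. SeO2 in Ac2O at 140 °C (Riley oxidation) gives (1S,4R,7S)-7-(bromomethyl)-1,7-dimethylbicyclo[2.2.1]heptane-2,3-dione F2. H2O2 with NaOH in aqueous MeOH at 0 °C cleaves the 1,2-diketone to 8.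

**Step 8 (fragment union and ring closure in one flask).** Three things can go wrong:
- nickel may activate the neopentyl bromide slowly;
- a free neopentyl radical can shift a hydrogen from C5;
- at the diketone stage the enolate next to the silyloxy carbon can expel silyloxide before the aldol closes.

The fallback sets out from 5 and 14 and comes back at 15. NaClO2, NaH2PO4 and 2-methylbut-2-ene in t-BuOH/H2O oxidise 5 to (3R)-3-methyl-3-[(triethylsilyl)oxy]pent-4-enoic acid F3. 1-Chloro-N,N,2-trimethylprop-1-en-1-amine converts it under neutral conditions into (3R)-3-methyl-3-[(triethylsilyl)oxy]pent-4-enoyl chloride F4. NiCl2(dme), dtbbpy and Mn in DMA at 20 °C join F4 and 14 in a thermal reductive cross-electrophile coupling to 15. Here 15 is isolated and cyclised at 0 °C with KOt-Bu as in the second half of step 8.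

**Step 10 (the proposed new cyclisation).** Possible failures are:
- attack at the other ortho carbon (ortho to OMe);
- sensitised [2+2] addition of the styrene to the enone alkene;
- oxidation of the product.

The fallback uses only known reactions, sets out from 16 and comes back at 21:
- TBAF/AcOH gives (3aS,7aR)-6-[(2R)-2-hydroxy-2-methylbut-3-en-1-yl]-5-(2-hydroxy-2-methylpropyl)-3a,7a-dimethyl-1,2,3,3a,7,7a-hexahydro-4H-inden-4-one F5.
- Commercial 4-methoxy-2-methylaniline is iodinated with N-iodosuccinimide to 2-iodo-4-methoxy-6-methylaniline F6.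
- NaNO2, HBr and CuBr (Sandmeyer) convert F6 into 2-bromo-1-iodo-5-methoxy-3-methylbenzene F7.
- Heck reaction of F5 at the C–I bond of F7 (Pd(OAc)2, Et3N, DMF, 80 °C) gives (3aS,7aR)-6-[(2R,3E)-4-(2-bromo-5-methoxy-3-methylphenyl)-2-hydroxy-2-methylbut-3-en-1-yl]-5-(2-hydroxy-2-methylpropyl)-3a,7a-dimethyl-1,2,3,3a,7,7a-hexahydro-4H-inden-4-one F8.
- fac-Ir(ppy)3 at 450 nm in MeCN isomerises it to (3aS,7aR)-6-[(2R,3Z)-4-(2-bromo-5-methoxy-3-methylphenyl)-2-hydroxy-2-methylbut-3-en-1-yl]-5-(2-hydroxy-2-methylpropyl)-3a,7a-dimethyl-1,2,3,3a,7,7a-hexahydro-4H-inden-4-one F9.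
- Pd(OAc)2, 2-(di-tert-butylphosphino)-1,1′-binaphthyl and Cs2CO3 in toluene at 80 °C close the pyran ring by intramolecular C–O coupling of the tertiary alcohol to 21.

Further compounds
F1 | step 5 | (1S,4S,7S)-7-(bromomethyl)-1,7-dimethylbicyclo[2.2.1]heptan-2-one | C[C@]12CC[C@H]([C@]1(C)CBr)CC2=O
F2 | step 5 | (1S,4R,7S)-7-(bromomethyl)-1,7-dimethylbicyclo[2.2.1]heptane-2,3-dione | C[C@]12CC[C@H]([C@]1(C)CBr)C(=O)C2=O
F3 | step 8 | (3R)-3-methyl-3-[(triethylsilyl)oxy]pent-4-enoic acid | OC(=O)C[C@](C)(C=C)O[Si](CC)(CC)CC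
F4 | step 8 | (3R)-3-methyl-3-[(triethylsilyl)oxy]pent-4-enoyl chloride | ClC(=O)C[C@](C)(C=C)O[Si](CC)(CC)CC
F5 | step 10 | (3aS,7aR)-6-[(2R)-2-hydroxy-2-methylbut-3-en-1-yl]-5-(2-hydroxy-2-methylpropyl)-3a,7a-dimethyl-1,2,3,3a,7,7a-hexahydro-4H-inden-4-one | C=C[C@@](C)(CC1=C(CC(C)(C)O)C(=O)[C@@]2(C)CCC[C@]2(C)C1)O
F6 | step 10 | 2-iodo-4-methoxy-6-methylaniline | COc1cc(C)c(N)c(I)c1
F7 | step 10 | 2-bromo-1-iodo-5-methoxy-3-methylbenzene | COc1cc(C)c(Br)c(I)c1
F8 | step 10 | (3aS,7aR)-6-[(2R,3E)-4-(2-bromo-5-methoxy-3-methylphenyl)-2-hydroxy-2-methylbut-3-en-1-yl]-5-(2-hydroxy-2-methylpropyl)-3a,7a-dimethyl-1,2,3,3a,7,7a-hexahydro-4H-inden-4-one | COc1cc(C)c(Br)c(/C=C/[C@@](C)(CC2=C(CC(C)(C)O)C(=O)[C@@]3(C)CCC[C@]3(C)C2)O)c1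
F9 | step 10 | (3aS,7aR)-6-[(2R,3Z)-4-(2-bromo-5-methoxy-3-methylphenyl)-2-hydroxy-2-methylbut-3-en-1-yl]-5-(2-hydroxy-2-methylpropyl)-3a,7a-dimethyl-1,2,3,3a,7,7a-hexahydro-4H-inden-4-one | COc1cc(C)c(Br)c(/C=C\[C@@](C)(CC2=C(CC(C)(C)O)C(=O)[C@@]3(C)CCC[C@]3(C)C2)O)c1
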